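**Plan**

- Retrosynthesis: the C2–Br and C3–Br bonds are cut first (back to a 2‑carboxylic acid with free C3–H), then N1–CH3, then the pyrrole bond N1–C7a (back to a vinyl azide), and last the C2=C3 alkene (aldehyde plus azidoacetate).
- Forward: the benzene ring is bought with both of its bromines in place. A condensation attaches the C3–C2–N unit, azide thermolysis closes the pyrrole ring (the only ring made), and N‑methylation, saponification and a double bromination with loss of CO2 finish the target.
- Enabling feature: C7a, the carbon bonded to N1, lies meta to both C4–Br and C6–Br. The benzo ring therefore maps onto a 2,4‑dibromophenyl group whose single free ortho C–H is the future C7a, so the pyrrole closure has only one possible site.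
- Stereochemistry: the target has no stereocentre. The only stereo‑element on the route is the Z alkene of the azidoacrylate, set in the condensation and lost on aromatisation.

Key step: step 2

Remark: the target is planar and achiral, so the request for a single enantiomer is met by the compound itself and no enantiocontrol is planned.

**Step 1**
Reactants: 1 2,4‑dibromobenzaldehyde; 2 methyl azidoacetate
Product: 4 methyl (Z)‑2‑azido‑3‑(2,4‑dibromophenyl)acrylate, via β‑hydroxy azido ester 3 (not isolated)
Conditions: NaOMe (4 equiv), 2 (4 equiv), MeOH, −10 → 0 °C
Reagents that add atoms: none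
Why: Knoevenagel‑type condensation as used in the Hemetsberger sequence: the azidoacetate enolate adds to the aldehyde and E1cB loss of hydroxide from aldol 3 should give the conjugated azide as the Z isomer (azide cis to aryl, ester and aryl apart), with methoxide matched to the methyl ester.

**Step 2**
Reactants: 4 methyl (Z)‑2‑azido‑3‑(2,4‑dibromophenyl)acrylate
Product: 6 methyl 4,6‑dibromo‑1H‑indole‑2‑carboxylate, via 2H‑azirine 5 (not isolated)
Conditions: xylenes (ca. 0.05 M), slow addition into the refluxing solvent, ca. 140 °C
Reagents that add atoms: none
Why: Heating expels N2 from the vinyl azide to give a vinyl nitrene in equilibrium with 2H‑azirine 5; the nitrogen then bonds to the ortho carbon of the arene and a [1,5]‑hydrogen shift from C7a to nitrogen restores aromaticity. This is the Hemetsberger–Knittel indole synthesis, a thermal nitrene C–H amination of an α‑azidocinnamate. The pyrrole ring closes through the N1–C7a bond in a formal 6π (1,5‑) electrocyclisation of the vinyl nitrene onto the benzene ring. No stereocentre is formed. The step needs regio‑ and chemoselectivity: the aryl ring of 4 has one ortho C–H only (the other ortho position carries the bromine that becomes C4–Br, the para bromine becomes C6–Br), and the metal‑free, base‑free conditions should leave both C–Br bonds and the ester untouched. Dilution and slow addition are chosen to hold back bimolecular decay of the azirine.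

**Step 3**
Reactants: 6 methyl 4,6‑dibromo‑1H‑indole‑2‑carboxylate
Product: 7 methyl 4,6‑dibromo‑1‑methyl‑1H‑indole‑2‑carboxylate
Conditions: MeI (1.5 equiv), K2CO3 (2 equiv), DMF, rt
Reagents that add atoms: iodomethane, CI
Why: The 2‑ester and the bromines acidify the indole N–H enough for carbonate, and the delocalised anion should be alkylated at nitrogen by SN2 attack on iodomethane (N‑alkylation of an indole‑2‑carboxylate).

**Step 4**
Reactants: 7 methyl 4,6‑dibromo‑1‑methyl‑1H‑indole‑2‑carboxylate
Product: 8 4,6‑dibromo‑1‑methyl‑1H‑indole‑2‑carboxylic acid
Conditions: LiOH·H2O (3 equiv), THF/MeOH/H2O (3:1:1), 40 °C; then 1 M HCl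
Reagents that add atoms: lithium hydroxide, [Li+].[OH-]
Why: Saponification (BAc2) of the methyl ester; aryl bromides and the N‑methyl group are inert to aqueous hydroxide at this temperature, and the N‑methylindole‑2‑carboxylic acid should survive acidification without losing CO2.

**Step 5**
Reactants: 8 4,6‑dibromo‑1‑methyl‑1H‑indole‑2‑carboxylic acid
Product: 10 2,3,4,6‑tetrabromo‑1‑methyl‑1H‑indole, via 3‑bromo acid 9 (not isolated)
Conditions: NBS (2.2 equiv), DMF, 0 °C → rt, dark
Reagents that add atoms: N‑bromosuccinimide, O=C1CCC(=O)N1Br
Why: Electrophilic bromination at C3, the most nucleophilic indole position, should give acid 9, and a second bromonium equivalent attacks C2 ipso to the carboxyl group with loss of CO2 (ionic halodecarboxylation of an electron‑rich heteroaryl carboxylic acid); the reverse order of the two events leads to the same product, and holding NBS near two equivalents should spare C5 and C7 of the deactivated benzo ring.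

**Compound list**

1 | 2,4‑dibromobenzaldehyde | O=Cc1ccc(Br)cc1Br | starting material
2 | methyl azidoacetate | COC(=O)CN=[N+]=[N-] | starting material
3 | methyl 2‑azido‑3‑(2,4‑dibromophenyl)‑3‑hydroxypropanoate (aldol adduct, diastereomer mixture, racemic) | COC(=O)C(N=[N+]=[N-])C(O)c1ccc(Br)cc1Br | intermediate
4 | methyl (Z)‑2‑azido‑3‑(2,4‑dibromophenyl)acrylate | COC(=O)/C(N=[N+]=[N-])=C/c1ccc(Br)cc1Br | intermediate
5 | methyl 2‑(2,4‑dibromophenyl)‑2H‑azirine‑3‑carboxylate (racemic) | COC(=O)C1=NC1c1ccc(Br)cc1Br | intermediate
6 | methyl 4,6‑dibromo‑1H‑indole‑2‑carboxylate | COC(=O)c1cc2c(Br)cc(Br)cc2[nH]1 | intermediate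
7 | methyl 4,6‑dibromo‑1‑methyl‑1H‑indole‑2‑carboxylate | COC(=O)c1cc2c(Br)cc(Br)cc2n1C | intermediate
8 | 4,6‑dibromo‑1‑methyl‑1H‑indole‑2‑carboxylic acid | OC(=O)c1cc2c(Br)cc(Br)cc2n1C | intermediate
9 | 3,4,6‑tribromo‑1‑methyl‑1H‑indole‑2‑carboxylic acid | OC(=O)c1c(Br)c2c(Br)cc(Br)cc2n1C | intermediate
10 | 2,3,4,6‑tetrabromo‑1‑methyl‑1H‑indole | Cn1c(Br)c(Br)c2c(Br)cc(Br)cc21 | target

**Totals**

Total step count: 5
Longest linear sequence: 5 steps (from 1)

**Steps most likely to fail**

Step 5. The ipso substitution may stall once C3 is brominated, because the tribrominated acid is a weak nucleophile, and forcing it with more reagent may brominate the benzo ring. The fallback separates loss of CO2 from bromination. It sets out from acid 8 and returns at target 10. Silver‑catalysed protodecarboxylation (Ag2CO3 cat., AcOH, DMSO, 120 °C) should give 4,6‑dibromo‑1‑methyl‑1H‑indole F1. One equivalent of NBS (DMF, 0 °C) should brominate C3 to give 3,4,6‑tribromo‑1‑methyl‑1H‑indole F2. A second equivalent of NBS (CH2Cl2, silica gel, rt) then brominates C2 and delivers 10.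

Step 1. The azidoacetate anion may lose nitrogen under the basic conditions faster than it adds to the hindered ortho‑bromo aldehyde, and the aldol may stall before dehydration. The fallback avoids the azido enolate and introduces the azide by substitution. It sets out from aldehyde 1 and returns at azidoacrylate 4. Wittig olefination with methyl (triphenylphosphoranylidene)acetate (toluene, 80 °C) should give methyl (E)‑3‑(2,4‑dibromophenyl)acrylate F3. Anti addition of Br2 (CH2Cl2, 0 °C) should give racemic methyl (2RS,3SR)‑2,3‑dibromo‑3‑(2,4‑dibromophenyl)propanoate F4. Sodium azide (3 equiv, DMF, rt to 50 °C) then displaces the α‑bromide and eliminates HBr to give 4. Either alkene geometry of 4 would serve, since both open to the same azirine in step 2.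

Step 2. Bimolecular consumption of the nitrene and azirine (dimers, tar) may outrun closure onto a ring deactivated by two bromines. The fallback replaces free‑nitrene thermolysis by metal‑nitrenoid C–H amination. It sets out from 4 and returns at 6. Rh2(O2CC3F7)4 (3–5 mol %) in toluene at 40–60 °C should form a rhodium nitrenoid that closes the same N1–C7a bond at a temperature where the free azirine does not build up. The aryl bromides are not expected to engage Rh(II). No compound outside the list is formed (F0).

**Further compounds**

F1 | step 5 | 4,6‑dibromo‑1‑methyl‑1H‑indole | Cn1ccc2c(Br)cc(Br)cc21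
F2 | step 5 | 3,4,6‑tribromo‑1‑methyl‑1H‑indole | Cn1cc(Br)c2c(Br)cc(Br)cc21
F3 | step 1 | methyl (E)‑3‑(2,4‑dibromophenyl)acrylate | COC(=O)/C=C/c1ccc(Br)cc1Br
F4 | step 1 | methyl (2RS,3SR)‑2,3‑dibromo‑3‑(2,4‑dibromophenyl)propanoate (racemate, 2R,3S enantiomer drawn) | COC(=O)[C@@H](Br)[C@@H](Br)c1ccc(Br)cc1Br
F0 | step 2 | none | none
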